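The easy step is one logarithm. In the beta run 17.3% of the electrophile stands after 40.0 min. I take ln of the inverse fraction, divide by that time and by the nucleophile charge, 1 M, and get the loss constant κ = 0.0439 /M/min, the fractional loss of electrophile per minute and per molar of nucleophile charged. The reading at 6.00 min gives 0.0438 /M/min as well, so the beta run's fall reads as first order in electrophile. Dividing by the charge is my assumption, since no run varies it, but Sunday's and Wednesday's hold the same charge.

| flask | electrophile | nucleophile | free base | remark | time |
|---|---|---|---|---|---|
| beta | 0.27 M | 1 M | 0.60 M | run made earlier |  |
| Sunday's | 0.40 M | 1.00 M | 0.600 M |  | 1.0 h |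
| Wednesday's | 0.40 M | 1.00 M | 0.900 M |  | 1.0 h |

beta run (percent of the electrophile charged)

| time / min | electrophile / % | target / % |
|---|---|---|
| 3.00 | 87.4 | 11.8 |
| 6.00 | 76.9 | 20.8 |
| 15.0 | 52.0 | 37.4 |
| 40.0 | 17.3 | 54.4 |

(standard deviation of a reading: 0.3 percentage points)

- part of the electrophile that has reacted at the end, Sunday's
- part of the electrophile that has reacted at the end, Wednesday's
- what raising the concentration of free base from its lowest to its highest value here does to the part of the electrophile that has reacted (changes below 5 percentage points count as none) (no change / it falls / it rises)

- the analysis behind the earlier runs scatters by 0.3 percentage points, standard deviation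
- no earlier run changes the charge of free base; that part of a forecast is a guess

Now the ladder, from quick to slow. In the beta run the electrophile halves every 15.8 min. Target lags behind it: at 3.00 min electrophile lost and target found differ by 0.8 percentage points, but from 15.0 min to 40.0 min target gains 17 points while the electrophile loses 35 points, about half. Yet the electrophile's fall keeps its constant through that gap. The nucleophile is drawn down meanwhile: taken one to one, the beta run has used 22.3% of its charge by 40.0 min with the constant unchanged, but Sunday's 0.40 M of electrophile can draw up to 40.0%, more than the beta run shows. That draw is not small, so carrying κ over on the charge is a risk I take, not a safe approximation. The free base is a guess, and I guess no change. So Sunday's and Wednesday's run 3.80 half-lives, and I expect 7.20% left, 92.8% reacted.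

The forecast says 92.9%, 93.2% and no change, but calls the step “roughly zero order in nucleophile”; there I part from it.

The flask gives 92.4% on Sunday's and 92.8% on Wednesday's, no change, a change of 0.45 points.

    electrophile + nucleophile → acid set free + target (k = 7.30 × 10⁻⁴ /M/s)
    nucleophile + acid set free ⇌ protonated nucleophile, settled at all times (K = 25.0 /M)
    acid set free + free base ⇌ salt of the base (K = 11000 /M, k = 0.0160 /M/s)
    electrophile + target → side product A (k = 0.00140 /M/s)
    acid set free + target → side product B (k = 7.10 × 10⁻⁴ /M/s)

Moved alone by the same factor, the settings shift Wednesday's answer thus: time (6.2 points), then nucleophile (5.9 points), then electrophile (0.49 points), then free base (0.29 points). κ leaves 7.20% on Wednesday's, and that flask holds 7.2%, with 65.9% of its nucleophile still free, so κ describes the electrophile's fall and does not say the nucleophile stayed at its charge. With 0.60 M of nucleophile in Wednesday's recipe, κ leaves 20.6%, and that flask holds 20.4% of its electrophile at 1.0 h.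

The data were computed for substances that don't exist; noise was put on by code.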